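**Plan**
Cuts: first the quinone C–N bond and the quinone oxygens (back to a 2,3,5,6-tetramethoxyphenyl group), then C11–aryl, then both C4–CH3 bonds. Last come C4–C5, C1–C10 and C9–C11, which leaves a ring B cyclohexenone, a vinyl anion and a four-carbon enone.
Enabling feature: in ring B, C9 (quaternary, bearing CH3 and C11) and C10 (ring-fusion CH) stand β and α to C5, next to the C8 methyl stereocentre, so C5 can be read as a former ketone. The C4 gem-dimethyl group beside the C5=C6 alkene is the trace left by deconjugative double methylation of a ring A 4-en-3-one.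
Forward order: ring B is made first as an enantioenriched 3,4-dimethylcyclohexenone, and ring A is annulated onto it in the same flask that installs the C9 vinyl group. C4 methylation, C3 deoxygenation, trimming of vinyl to the C11 aldehyde, aryl attachment, C11 deoxygenation and the quinone/amine endgame follow.
Stereochemistry: C8 comes from an enamine-catalysed Michael addition, C9 from cuprate delivery anti to the C8 methyl, and C10 from base equilibration to the isomer with C1 equatorial on ring B (H-10 cis to C11).

Key step: step 6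

Numbering used: ring A = C1, C2, C3, C4, C5, C10; ring B = C5 to C10; C11 = the carbon between C9 and the arene or quinone ring.
Assumption: four centres form as mixtures of no consequence, are erased later, and are left undefined in the SMILES: the silyl-bearing carbon of the Michael adduct, C4 of the monomethylated ketone, the secondary carbinol carbon of the osmylation diol, and the C11 carbinol carbon of the aryl adduct and its xanthate.

Step 1
Reactants: 1 propanal; 2 methyl vinyl ketone (but-3-en-2-one)
Product: 3 (S)-2-methyl-5-oxohexanal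
Conditions: (R)-α,α-diphenylprolinol methyl ether (5 mol %), ethyl 3,4-dihydroxybenzoate (20 mol %), neat, 4 °C
Reagents that add atoms: none
Why: Enamine-catalysed asymmetric Michael addition, in which the E-enamine of propanal with the (R)-configured prolinol ether offers only the face remote from the CPh2OMe group to the catechol-activated enone, which should set the future C8 centre as S.

Step 2
Reactants: 3 (S)-2-methyl-5-oxohexanal
Product: 4 (S)-4-methylcyclohex-2-en-1-one
Conditions: LiOH (0.1 equiv), i-PrOH, rt
Reagents that add atoms: none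
Why: Intramolecular aldol condensation (6-(enolendo)-exo-trig, the only ring size open to this keto aldehyde) under mild catalytic base that should leave the methyl-bearing centre intact.

Step 3
Reactants: 4 (S)-4-methylcyclohex-2-en-1-one
Product: 5 {[(3R,4S)-3,4-dimethylcyclohex-1-en-1-yl]oxy}trimethylsilane (methyl groups trans)
Conditions: Me2CuLi (from MeLi and CuI), Et2O, −78 → −20 °C; then Me3SiCl, Et3N, −20 °C → rt
Reagents that add atoms: lithium dimethylcuprate, [Li+].C[Cu-]C; chlorotrimethylsilane, C[Si](C)(C)Cl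
Why: Gilman cuprate 1,4-addition followed by O-silylation of the regiodefined enolate, with the methyl group entering anti to the C4 methyl at a centre that step 4 erases again.

Step 4
Reactants: 5 {[(3R,4S)-3,4-dimethylcyclohex-1-en-1-yl]oxy}trimethylsilane
Product: 6 (S)-3,4-dimethylcyclohex-2-en-1-one
Conditions: Pd(OAc)2 (10 mol %), O2 (1 atm), DMSO, rt
Reagents that add atoms: none
Why: Saegusa–Ito oxidation in its aerobic catalytic form, in which the divalent palladium enolate bound at C2 can lose only the C3 hydride, so the alkene returns between C2 and C3 and the C4 stereocentre is not touched.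

Step 5
Reactants: 7 (1-bromoethenyl)trimethylsilane; 8 N-methoxy-N-methylacetamide
Product: 10 3-(trimethylsilyl)but-3-en-2-one, via 1-(trimethylsilyl)ethenylmagnesium bromide 9 (not isolated)
Conditions: Mg, THF, reflux; then 8, 0 °C; cold 1 M HCl
Reagents that add atoms: none
Why: Weinreb ketone synthesis with an α-silylvinyl Grignard reagent, which stops at the ketone level until the cold acidic quench, and that quench also keeps the released amine protonated and away from the new Michael acceptor.

Step 6
Reactants: 6 (S)-3,4-dimethylcyclohex-2-en-1-one; 11 vinylmagnesium bromide; 10 3-(trimethylsilyl)but-3-en-2-one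
Product: 15 (4aR,5R,6S)-5-ethenyl-5,6-dimethyl-4,4a,5,6,7,8-hexahydronaphthalen-2(3H)-one, via bromomagnesium enolate 12 (not isolated), via alpha-silyl diketone 13 (not isolated), via desilylated diketone 14 (not isolated)
Conditions: 11 (1.2 equiv), CuBr·SMe2 (0.2 equiv), THF/Me2S, −78 °C, then 6, −78 → −40 °C; 10 (1.5 equiv), −78 → −20 °C; KOH, MeOH, same flask, reflux
Reagents that add atoms: none
Why: A bromomagnesium vinylcuprate formed from 11 and CuBr·SMe2 transfers vinyl to the β carbon C9 of 6 (C9–C11), the enolate 12, which exists only as the C5=C10 regioisomer, adds through C10 to the CH2 terminus of 10 (C1–C10), and methanolic KOH then protonates the adduct, removes silicon (13 to 14) and drives condensation of the methyl carbon C4 onto the C5 carbonyl (C4–C5). The closest known reaction type is the conjugate addition–annulation form of the Robinson annulation with an α-silyl vinyl ketone, established for cuprate-derived cyclohexanone enolates. Ring A closes by a 6-(enolendo)-exo-trig aldol addition, since C3 and C4 of the attacking enolate both end up inside the new ring, followed by E1cB loss of water to the conjugated enone. C9 is controlled by the C8 methyl, which allylic 1,2-strain with the C9 methyl holds pseudoaxial in the half-chair of 6, so that stereoelectronically preferred axial delivery occurs on the opposite face and places vinyl trans to it and the two methyl groups cis. C10 is controlled thermodynamically, being α to the C5 ketone in 13 and 14 and vinylogously acidic in 15, so the base should settle it as the isomer with C1 equatorial on ring B and H-10 axial and cis to C11, in which only the C9 methyl is axial. The step needs 1,4- over 1,2-addition (secured by copper), capture at C10 before the enolate can shift to C6 and before the acceptor polymerises (secured by silicon, which stabilises and shields the adduct carbanion), and fused rather than bridged ketol formation (only the fused ketol can dehydrate irreversibly).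

Step 7
Reactants: 15 (4aR,5R,6S)-5-ethenyl-5,6-dimethyl-4,4a,5,6,7,8-hexahydronaphthalen-2(3H)-one
Product: 17 (4aS,5R,6S)-5-ethenyl-1,1,5,6-tetramethyl-3,4,4a,5,6,7-hexahydronaphthalen-2(1H)-one, via monomethyl beta,gamma-enone 16 (not isolated)
Conditions: KOt-Bu (3 equiv), MeI (4 equiv), t-BuOH, rt
Reagents that add atoms: iodomethane, CI
Why: Deconjugative α,α-dimethylation of a 4-en-3-one through its extended dienolate, in which γ-deprotonation at the C6 methylene rather than at the tertiary C10–H next to quaternary C9 gives the heteroannular 3,5-dienolate, and this alkylates twice at C4 and leaves the alkene at C5=C6 with no stereocentre changed.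

Step 8
Reactants: 17 (4aS,5R,6S)-5-ethenyl-1,1,5,6-tetramethyl-3,4,4a,5,6,7-hexahydronaphthalen-2(1H)-one
Product: 19 (1R,2S,8aS)-1-ethenyl-1,2,5,5-tetramethyl-1,2,3,5,6,7,8,8a-octahydronaphthalene, via hydrazone 18 (not isolated)
Conditions: N2H4·H2O, KOH, diethylene glycol, Ar (degassed), 130 °C then 200 °C
Reagents that add atoms: none
Why: Wolff–Kishner reduction (Huang-Minlon procedure), which is established for α-quaternary 4,4-dimethyl-3-oxo terpenoids, cannot move either alkene because C4 and C9 are quaternary, and spares the vinyl group as long as air, and hence diimide, is excluded.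

Step 9
Reactants: 19 (1R,2S,8aS)-1-ethenyl-1,2,5,5-tetramethyl-1,2,3,5,6,7,8,8a-octahydronaphthalene
Product: 21 (1R,2S,8aR)-1,2,5,5-tetramethyl-1,2,3,5,6,7,8,8a-octahydronaphthalene-1-carbaldehyde, via vicinal diol 20 (not isolated)
Conditions: OsO4 (2 mol %), NaIO4 (2.5 equiv), 2,6-lutidine (2 equiv), 1,4-dioxane/H2O, rt, stopped at consumption of 19
Reagents that add atoms: osmium tetroxide, O=[Os](=O)(=O)=O; sodium periodate, [Na+].[O-]I(=O)(=O)=O
Why: Lemieux–Johnson cleavage in which OsO4 should discriminate on steric grounds, because the terminal CH2 of the vinyl group is open whereas C5=C6 behaves as a 1-tert-alkylcyclohexene flanked by the C4 gem-dimethyl group and screened on one face by the axial C9 methyl.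

Step 10
Reactants: 21 (1R,2S,8aR)-1,2,5,5-tetramethyl-1,2,3,5,6,7,8,8a-octahydronaphthalene-1-carbaldehyde; 22 1,2,4,5-tetramethoxybenzene
Product: 24 [(1R,2S,8aR)-1,2,5,5-tetramethyl-1,2,3,5,6,7,8,8a-octahydronaphthalen-1-yl](2,3,5,6-tetramethoxyphenyl)methanol, via 2,3,5,6-tetramethoxyphenyllithium 23 (not isolated)
Conditions: 22, n-BuLi, THF, 0 °C → rt; then 21, −78 → 0 °C; H2O
Reagents that add atoms: none
Why: Directed ortho-lithiation at the position flanked by two methoxy groups followed by 1,2-addition to a non-enolisable aldehyde, creating a C11 carbinol centre whose configuration is irrelevant because step 12 removes it.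

Step 11
Reactants: 24 [(1R,2S,8aR)-1,2,5,5-tetramethyl-1,2,3,5,6,7,8,8a-octahydronaphthalen-1-yl](2,3,5,6-tetramethoxyphenyl)methanol
Product: 25 O-{[(1R,2S,8aR)-1,2,5,5-tetramethyl-1,2,3,5,6,7,8,8a-octahydronaphthalen-1-yl](2,3,5,6-tetramethoxyphenyl)methyl} S-methyl carbonodithioate
Conditions: NaN(SiMe3)2, THF, −78 °C; CS2; MeI, −78 °C → rt
Reagents that add atoms: carbon disulfide, S=C=S; iodomethane, CI
Why: Standard xanthate formation from the sodium alkoxide, helped here by the absence of any β-hydrogen (quaternary C9 on one side, aryl on the other), which rules out Chugaev elimination.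

Step 12
Reactants: 25 O-{[(1R,2S,8aR)-1,2,5,5-tetramethyl-1,2,3,5,6,7,8,8a-octahydronaphthalen-1-yl](2,3,5,6-tetramethoxyphenyl)methyl} S-methyl carbonodithioate
Product: 26 3-{[(1R,2S,8aS)-1,2,5,5-tetramethyl-1,2,3,5,6,7,8,8a-octahydronaphthalen-1-yl]methyl}-1,2,4,5-tetramethoxybenzene
Conditions: Bu3SnH, AIBN, toluene, 90 °C
Reagents that add atoms: none
Why: Barton–McCombie deoxygenation through a benzylic C11 radical that the stannane should reduce before it can reach the geometrically remote C5=C6 bond, a neutral process that avoids the cationic 1,2-shifts open to a neopentyl benzylic centre.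

Step 13
Reactants: 26 3-{[(1R,2S,8aS)-1,2,5,5-tetramethyl-1,2,3,5,6,7,8,8a-octahydronaphthalen-1-yl]methyl}-1,2,4,5-tetramethoxybenzene
Product: 27 2,5-dimethoxy-3-{[(1R,2S,8aS)-1,2,5,5-tetramethyl-1,2,3,5,6,7,8,8a-octahydronaphthalen-1-yl]methyl}cyclohexa-2,5-diene-1,4-dione
Conditions: (NH4)2Ce(NO3)6 (2.5 equiv), MeCN/H2O, 0 °C
Reagents that add atoms: water, O
Why: Oxidative demethylation of a 1,4-dimethoxyarene by tetravalent cerium, in which either para pair of methoxy groups leads by symmetry to the same 2,5-dimethoxy-1,4-benzoquinone and the isolated alkene is not attacked at this temperature.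

Step 14
Reactants: 27 2,5-dimethoxy-3-{[(1R,2S,8aS)-1,2,5,5-tetramethyl-1,2,3,5,6,7,8,8a-octahydronaphthalen-1-yl]methyl}cyclohexa-2,5-diene-1,4-dione
Product: 28 2-hydroxy-5-methoxy-3-{[(1R,2S,8aS)-1,2,5,5-tetramethyl-1,2,3,5,6,7,8,8a-octahydronaphthalen-1-yl]methyl}cyclohexa-2,5-diene-1,4-dione
Conditions: KOH, MeOH/H2O, rt; then 1 M HCl
Reagents that add atoms: potassium hydroxide, [K+].[OH-]
Why: Addition–elimination of hydroxide on a vinylogous ester, expected at the methoxy group next to the bulky C11 substituent because that group is twisted out of conjugation and so sits on the more electrophilic carbon, as is usual for 3-alkyl-2,5-dimethoxybenzoquinones.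

Step 15
Reactants: 28 2-hydroxy-5-methoxy-3-{[(1R,2S,8aS)-1,2,5,5-tetramethyl-1,2,3,5,6,7,8,8a-octahydronaphthalen-1-yl]methyl}cyclohexa-2,5-diene-1,4-dione; 29 isopentylamine (3-methylbutan-1-amine)
Product: 30 nakijiquinone M, 2-hydroxy-5-[(3-methylbutyl)amino]-3-{[(1R,2S,8aS)-1,2,5,5-tetramethyl-1,2,3,5,6,7,8,8a-octahydronaphthalen-1-yl]methyl}cyclohexa-2,5-diene-1,4-dione
Conditions: 29 (3 equiv), EtOH, rt → 40 °C; dilute citric acid wash
Reagents that add atoms: none
Why: Conjugate addition–elimination of the primary amine at the only remaining vinylogous ester carbon gives the vinylogous amide, the standard conversion of 2-hydroxy-5-methoxyquinones into their 5-alkylamino analogues, and touches no stereocentre.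

**Compound list**
1 | propanal | CCC=O | starting material
2 | methyl vinyl ketone | C=CC(C)=O | starting material
3 | (S)-2-methyl-5-oxohexanal | CC(=O)CC[C@@H](C=O)C | intermediate
4 | (S)-4-methylcyclohex-2-en-1-one | O=C1C=C[C@@H](C)CC1 | intermediate
5 | {[(3R,4S)-3,4-dimethylcyclohex-1-en-1-yl]oxy}trimethylsilane | C[Si](C)(C)OC1=C[C@H](C)[C@@H](C)CC1 | intermediate
6 | (S)-3,4-dimethylcyclohex-2-en-1-one | CC1=CC(=O)CC[C@@H]1C | intermediate
7 | (1-bromoethenyl)trimethylsilane | C=C(Br)[Si](C)(C)C | starting material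
8 | N-methoxy-N-methylacetamide | CC(=O)N(C)OC | starting material
9 | [1-(trimethylsilyl)ethenyl]magnesium bromide | C=C([Mg]Br)[Si](C)(C)C | intermediate
10 | 3-(trimethylsilyl)but-3-en-2-one | CC(=O)C(=C)[Si](C)(C)C | intermediate
11 | vinylmagnesium bromide | C=C[Mg]Br | starting material
12 | bromomagnesium (3R,4S)-3-ethenyl-3,4-dimethylcyclohex-1-en-1-olate | C=C[C@@]1(C)C=C(O[Mg]Br)CC[C@@H]1C | intermediate
13 | (2S,3R,4S)-3-ethenyl-3,4-dimethyl-2-[3-oxo-2-(trimethylsilyl)butyl]cyclohexan-1-one (C10 drawn as equilibrated) | C=C[C@@]1(C)[C@H](CC(C(C)=O)[Si](C)(C)C)C(=O)CC[C@@H]1C | intermediate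
14 | (2S,3R,4S)-3-ethenyl-3,4-dimethyl-2-(3-oxobutyl)cyclohexan-1-one | C=C[C@@]1(C)[C@H](CCC(C)=O)C(=O)CC[C@@H]1C | intermediate
15 | (4aR,5R,6S)-5-ethenyl-5,6-dimethyl-4,4a,5,6,7,8-hexahydronaphthalen-2(3H)-one | C=C[C@@]1(C)[C@@H]2CCC(=O)C=C2CC[C@@H]1C | intermediate
16 | (4aR,5R,6S)-5-ethenyl-1,5,6-trimethyl-3,4,4a,5,6,7-hexahydronaphthalen-2(1H)-one (C1 epimers) | C=C[C@@]1(C)[C@@H]2CCC(=O)C(C)C2=CC[C@@H]1C | intermediate
17 | (4aS,5R,6S)-5-ethenyl-1,1,5,6-tetramethyl-3,4,4a,5,6,7-hexahydronaphthalen-2(1H)-one | C=C[C@@]1(C)[C@@H]2CCC(=O)C(C)(C)C2=CC[C@@H]1C | intermediate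
18 | hydrazone of 17 | C=C[C@@]1(C)[C@@H]2CCC(=NN)C(C)(C)C2=CC[C@@H]1C | intermediate
19 | (1R,2S,8aS)-1-ethenyl-1,2,5,5-tetramethyl-1,2,3,5,6,7,8,8a-octahydronaphthalene | C=C[C@@]1(C)[C@@H]2CCCC(C)(C)C2=CC[C@@H]1C | intermediate
20 | 1-[(1R,2S,8aR)-1,2,5,5-tetramethyl-1,2,3,5,6,7,8,8a-octahydronaphthalen-1-yl]ethane-1,2-diol | OCC(O)[C@@]1(C)[C@@H]2CCCC(C)(C)C2=CC[C@@H]1C | intermediate
21 | (1R,2S,8aR)-1,2,5,5-tetramethyl-1,2,3,5,6,7,8,8a-octahydronaphthalene-1-carbaldehyde | O=C[C@@]1(C)[C@@H]2CCCC(C)(C)C2=CC[C@@H]1C | intermediate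
22 | 1,2,4,5-tetramethoxybenzene | COc1cc(OC)c(OC)cc1OC | starting material
23 | 2,3,5,6-tetramethoxyphenyllithium | [Li]c1c(OC)c(OC)cc(OC)c1OC | intermediate
24 | [(1R,2S,8aR)-1,2,5,5-tetramethyl-1,2,3,5,6,7,8,8a-octahydronaphthalen-1-yl](2,3,5,6-tetramethoxyphenyl)methanol | COc1cc(OC)c(OC)c(C(O)[C@@]2(C)[C@@H]3CCCC(C)(C)C3=CC[C@@H]2C)c1OC | intermediate
25 | O-{[(1R,2S,8aR)-1,2,5,5-tetramethyl-1,2,3,5,6,7,8,8a-octahydronaphthalen-1-yl](2,3,5,6-tetramethoxyphenyl)methyl} S-methyl carbonodithioate | COc1cc(OC)c(OC)c(C(OC(=S)SC)[C@@]2(C)[C@@H]3CCCC(C)(C)C3=CC[C@@H]2C)c1OC | intermediate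
26 | 3-{[(1R,2S,8aS)-1,2,5,5-tetramethyl-1,2,3,5,6,7,8,8a-octahydronaphthalen-1-yl]methyl}-1,2,4,5-tetramethoxybenzene | COc1cc(OC)c(OC)c(C[C@@]2(C)[C@@H]3CCCC(C)(C)C3=CC[C@@H]2C)c1OC | intermediate
27 | 2,5-dimethoxy-3-{[(1R,2S,8aS)-1,2,5,5-tetramethyl-1,2,3,5,6,7,8,8a-octahydronaphthalen-1-yl]methyl}cyclohexa-2,5-diene-1,4-dione | COC1=CC(=O)C(OC)=C(C[C@@]2(C)[C@@H]3CCCC(C)(C)C3=CC[C@@H]2C)C1=O | intermediate
28 | 2-hydroxy-5-methoxy-3-{[(1R,2S,8aS)-1,2,5,5-tetramethyl-1,2,3,5,6,7,8,8a-octahydronaphthalen-1-yl]methyl}cyclohexa-2,5-diene-1,4-dione | COC1=CC(=O)C(O)=C(C[C@@]2(C)[C@@H]3CCCC(C)(C)C3=CC[C@@H]2C)C1=O | intermediate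
29 | isopentylamine | CC(C)CCN | starting material
30 | nakijiquinone M | CC(C)CCNC1=CC(=O)C(O)=C(C[C@@]2(C)[C@@H]3CCCC(C)(C)C3=CC[C@@H]2C)C1=O | target

**Step count**
Total step count: 15. Longest linear sequence: 14 steps (steps 1–4 and 6–15, from propanal and methyl vinyl ketone). Step 5 is a one-step side branch.

**Steps most likely to fail**

Step 6. The Michael capture of the hindered C10 enolate, which sits next to quaternary C9, may be slow. Proton transfer and anionic consumption of the acceptor could then overtake C1–C10 bond formation. The fallback sets out from 6 and 11. The same copper-catalysed vinyl addition is run in the presence of Me3SiCl, and the enolate is isolated as the trimethylsilyl enol ether F1. A Mukaiyama–Michael reaction of F1 with methyl vinyl ketone 2 (TiCl4, CH2Cl2, −78 °C) forms C1–C10 under Lewis acid rather than anionic control. This comes back to the route at diketone 14, now isolated, which KOH in MeOH equilibrates at C10 and closes to 15.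

Step 7. Competing γ-deprotonation at C10 under equilibrating base would move the alkene to C5=C10, and excess base could over-methylate at C2. The fallback sets out from 15.
- Soft enolisation (Me3SiOSO2CF3, Et3N, CH2Cl2, 0 °C) removes the more accessible C6 proton and gives the heteroannular silyl dienol ether F2, whose regiochemistry can be checked and purified before any C–C bond is made.
- MeLi in THF releases the lithium 3,5-dienolate F3 under aprotic, non-equilibrating conditions, and MeI alkylates it at C4 to give 16, here isolated.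
- A second deprotonation at the doubly activated C4–H (KH, THF) followed by MeI comes back to the route at 17.

Step 9. Osmylation may not discriminate well enough between the neopentyl vinyl group and the more electron-rich ring alkene. The fallback sets out from 19 and relies on hydroboration, where the preference for a monosubstituted alkene is far larger.
- 9-Borabicyclo[3.3.1]nonane in THF gives the B-alkylborane F4, and NaOH/H2O2 converts it into the primary alcohol F5.
- Dess–Martin oxidation gives the homologous aldehyde F6.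
- Condensation with piperidine over molecular sieves gives the E-enamine F7.
- Oxidative cleavage of the very electron-rich enamine double bond (O2, CuCl cat, MeCN) removes the extra carbon and comes back to the route at 21.

**Further compounds**
F1 | step 6 | {[(3R,4S)-3-ethenyl-3,4-dimethylcyclohex-1-en-1-yl]oxy}trimethylsilane | C=C[C@@]1(C)C=C(O[Si](C)(C)C)CC[C@@H]1C
F2 | step 7 | {[(4aR,5R,6S)-5-ethenyl-5,6-dimethyl-3,4,4a,5,6,7-hexahydronaphthalen-2-yl]oxy}trimethylsilane | C=C[C@@]1(C)[C@@H]2CCC(O[Si](C)(C)C)=CC2=CC[C@@H]1C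
F3 | step 7 | lithium (4aR,5R,6S)-5-ethenyl-5,6-dimethyl-3,4,4a,5,6,7-hexahydronaphthalen-2-olate | C=C[C@@]1(C)[C@@H]2CCC(O[Li])=CC2=CC[C@@H]1C
F4 | step 9 | 9-{2-[(1R,2S,8aS)-1,2,5,5-tetramethyl-1,2,3,5,6,7,8,8a-octahydronaphthalen-1-yl]ethyl}-9-borabicyclo[3.3.1]nonane | C1CC2CCCC(C1)B2CC[C@@]3(C)[C@@H]4CCCC(C)(C)C4=CC[C@@H]3C
F5 | step 9 | 2-[(1R,2S,8aS)-1,2,5,5-tetramethyl-1,2,3,5,6,7,8,8a-octahydronaphthalen-1-yl]ethan-1-ol | OCC[C@@]1(C)[C@@H]2CCCC(C)(C)C2=CC[C@@H]1C
F6 | step 9 | 2-[(1R,2S,8aS)-1,2,5,5-tetramethyl-1,2,3,5,6,7,8,8a-octahydronaphthalen-1-yl]acetaldehyde | O=CC[C@@]1(C)[C@@H]2CCCC(C)(C)C2=CC[C@@H]1C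
F7 | step 9 | 1-{(E)-2-[(1R,2S,8aS)-1,2,5,5-tetramethyl-1,2,3,5,6,7,8,8a-octahydronaphthalen-1-yl]ethenyl}piperidine | C1CCCCN1/C=C/[C@@]2(C)[C@@H]3CCCC(C)(C)C3=CC[C@@H]2C
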